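## Retrosynthetic overview
1. The angelate is put on last by acylating the C3–OH of the cis-(2R,3R)-alcohol. No bond to a stereocentre is broken.
2. The key disconnection is C2–C3, between the formyl carbon and the ArO–CH2 carbon of an open-chain ether-aldehyde. Both are natural acceptor carbons. The ether carbon is made a donor as a γ-aryloxyallylchromium species (a 1-oxyallyl anion, a homoenolate-type synthon) by allylic C–H abstraction and chromium capture.
3. This isomerisation closes the dihydrofuran ring and sets both stereocentres. It is the only ring formed; the benzene ring is bought.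
4. The ether-aldehyde comes from 5-acetyl-2,4-dihydroxybenzaldehyde and 2-methylidenepropane-1,3-diyl diacetate (O1–CH2 bond). The diacetate brings the whole C4 side chain with its acetate.
5. The dihydroxy aldehyde comes from 2,4-dimethoxyacetophenone by C5 formylation and double demethylation.

Assumption: precedent does not predict the sense of induction in step 4. One test run fixes which ligand antipode gives (2R,3R)-8 (both antipodes are commercial), and the structures below show the required outcome.

## Route

Step 1
Reactants: 1 1-(2,4-dimethoxyphenyl)ethan-1-one (2,4-dimethoxyacetophenone)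
Product: 2 5-acetyl-2,4-dimethoxybenzaldehyde
Conditions: Cl2CHOMe (1.5 equiv), TiCl4 (2.5 equiv), CH2Cl2, 0 °C to rt; ice/1 M HCl work-up
Reagents that add atoms: dichloromethyl methyl ether, COC(Cl)Cl; water, O
Why: In this Rieche formylation (electrophilic aromatic substitution) C5 is para to one methoxy group and ortho to the other and is the only unhindered activated position, because C3 is flanked by both methoxy groups; no stereocentre is formed.

Step 2
Reactants: 2 5-acetyl-2,4-dimethoxybenzaldehyde
Product: 3 5-acetyl-2,4-dihydroxybenzaldehyde
Conditions: BCl3 (3 equiv), CH2Cl2, −78 °C to rt; aqueous work-up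
Reagents that add atoms: none
Why: This is a chelation-assisted aryl methyl ether cleavage in which each methoxy group sits ortho to a carbonyl group, so BCl3 binds in a six-membered chelate and chloride removes the methyl group while aldehyde and ketone survive.

Step 3
Reactants: 3 5-acetyl-2,4-dihydroxybenzaldehyde; 4 2-methylidenepropane-1,3-diyl diacetate
Product: 5 2-[(4-acetyl-2-formyl-5-hydroxyphenoxy)methyl]prop-2-en-1-yl acetate
Conditions: 4 (3 equiv, excess recovered), Pd(PPh3)4 (3 mol%), Et3N (1.2 equiv), THF, 40 °C
Reagents that add atoms: none
Why: In this Tsuji–Trost O-allylation the symmetrical 2-(acetoxymethyl)allylpalladium cation gives one constitutional isomer, excess 4 suppresses double substitution, the hydroxyl ortho to the formyl group reacts because it is the more acidic one (estimated about one pKa unit), and reversible ionisation of the electron-poor aryl ether lets the mixture settle on the isomer that keeps the stronger O–H···O=C(CH3) hydrogen bond.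

Step 4
Reactants: 5 2-[(4-acetyl-2-formyl-5-hydroxyphenoxy)methyl]prop-2-en-1-yl acetate
Product: 8 2-[(2R,3R)-5-acetyl-3,6-dihydroxy-2,3-dihydro-1-benzofuran-2-yl]prop-2-en-1-yl acetate (cis), via 1-aryloxyallyl radical 6 (not isolated), via allylchromium dichloride 7 (not isolated)
Conditions: CrCl2 (10 mol%), the enantiomer of cis,cis-2,2'-(cyclopropane-1,1-diyl)bis(3a,8a-dihydro-8H-indeno[1,2-d]oxazole) (12 mol%) that gives (2R,3R)-8, 9-mesityl-10-methylacridinium tetrafluoroborate (3 mol%), O,O'-(biphenyl-2,2'-diyl) N-(trifluoromethylsulfonyl)phosphoramidothioate (10 mol%), 2,6-lutidine (20 mol%), CH2Cl2 (0.02 M), 450 nm LED, 20 °C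
Reagents that add atoms: none
Why: Proposed new method: the photo-oxidised thiophosphoramide anion gives a sulfur radical that abstracts the weakest C–H of 5 (allylic and alpha to oxygen; abstraction of the formyl hydrogen followed by a 1,5-hydrogen shift reaches the same site) to give 6, divalent chromium traps 6 at its free CH2 end to give nucleophilic 7 (a 1-oxyallyl anion, homoenolate-type donor, that bonds here through its oxygen-bearing carbon), and 7 adds to the neighbouring formyl carbon through a closed six-membered transition state, so two natural acceptor carbons are joined in a redox-neutral isomerisation (the trivalent chromium alkoxide is protonated by the thiophosphoramide and the acridine radical returns chromium to the divalent state); abstraction at the acetoxymethyl group can lead only to a slow seven-membered closure and is repaired by reverse hydrogen transfer; the flat benzo tether allows a ring torsion of only about 40° at the forming bond, so the Cr–O and C2–C(vinyl) bonds can be gauche only when they lie on the same face, which gives the cis ring, and the chiral bis(oxazoline) on chromium selects the aldehyde face and hence (2R,3R); the lutidine buffer prevents acid dehydration to the benzofuran; the closest known reaction types are the photoredox/hydrogen-atom-transfer/chromium asymmetric allylation of aldehydes with simple alkenes and the Nozaki–Hiyama–Kishi additions of γ-oxygenated allylchromium reagents made from acrolein acetals or 3-halopropenyl esters.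

Step 5
Reactants: 8 2-[(2R,3R)-5-acetyl-3,6-dihydroxy-2,3-dihydro-1-benzofuran-2-yl]prop-2-en-1-yl acetate; 9 angelic acid, (2Z)-2-methylbut-2-enoic acid
Product: 11 (2R,3R)-5-acetyl-2-[3-(acetyloxy)prop-1-en-2-yl]-6-hydroxy-2,3-dihydro-1-benzofuran-3-yl (2Z)-2-methylbut-2-enoate (target), via angeloyl chloride 10 (not isolated)
Conditions: 9 (1.5 equiv), 1-chloro-N,N,2-trimethylprop-1-en-1-amine (1.4 equiv), CH2Cl2, 0 °C, 1 h; then 8, 2,6-lutidine (3 equiv), CH2Cl2, 0 °C to rt
Reagents that add atoms: 1-chloro-N,N,2-trimethylprop-1-en-1-amine, CC(C)=C(Cl)N(C)C (supplies only the chlorine of 10)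
Why: In this O-acylation the acid chloride is made under neutral conditions, the weak non-nucleophilic base avoids both addition–elimination Z-to-E isomerisation and vinylketene formation, the free secondary alcohol is more nucleophilic than the un-ionised ketone-chelated phenol, and both stereocentres are retained because the C3–O bond is not broken.

## Compound list
1 | 1-(2,4-dimethoxyphenyl)ethan-1-one | CC(=O)c1ccc(OC)cc1OC | starting material
2 | 5-acetyl-2,4-dimethoxybenzaldehyde | CC(=O)c1cc(C=O)c(OC)cc1OC | intermediate
3 | 5-acetyl-2,4-dihydroxybenzaldehyde | CC(=O)c1cc(C=O)c(O)cc1O | intermediate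
4 | 2-methylidenepropane-1,3-diyl diacetate | C=C(COC(C)=O)COC(C)=O | starting material
5 | 2-[(4-acetyl-2-formyl-5-hydroxyphenoxy)methyl]prop-2-en-1-yl acetate | C=C(COC(C)=O)COc1cc(O)c(C(C)=O)cc1C=O | intermediate
6 | 1-(4-acetyl-2-formyl-5-hydroxyphenoxy)-2-(acetoxymethyl)allyl radical | C=C(COC(C)=O)[CH]Oc1cc(O)c(C(C)=O)cc1C=O | intermediate
7 | [2-(acetoxymethyl)-3-(4-acetyl-2-formyl-5-hydroxyphenoxy)prop-2-en-1-yl]chromium dichloride (trivalent chromium, bis(oxazoline) omitted, alkene geometry labile) | CC(=O)OCC(C[Cr](Cl)Cl)=COc1cc(O)c(C(C)=O)cc1C=O | intermediate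
8 | 2-[(2R,3R)-5-acetyl-3,6-dihydroxy-2,3-dihydro-1-benzofuran-2-yl]prop-2-en-1-yl acetate (cis) | C=C(COC(C)=O)[C@H]1Oc2cc(O)c(C(C)=O)cc2[C@H]1O | intermediate
9 | angelic acid, (2Z)-2-methylbut-2-enoic acid | C/C=C(/C)C(=O)O | starting material
10 | angeloyl chloride, (2Z)-2-methylbut-2-enoyl chloride | C/C=C(/C)C(=O)Cl | intermediate
11 | (2R,3R)-5-acetyl-2-[3-(acetyloxy)prop-1-en-2-yl]-6-hydroxy-2,3-dihydro-1-benzofuran-3-yl (2Z)-2-methylbut-2-enoate | C=C(COC(C)=O)[C@H]1Oc2cc(O)c(C(C)=O)cc2[C@H]1OC(=O)/C(C)=C\C | target

Total step count: 5. Longest linear sequence: 5 (1 → 2 → 3 → 5 → 8 → 11).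

## Steps most likely to fail

**Step 4.** The risks are:
- the site selectivity of hydrogen abstraction;
- binding of the hydroxy-ketone unit to chromium;
- dehydration of 8 to the benzofuran;
- an unknown enantiomeric excess.

The fallback sets out from 3 and comes back at 8. It replaces C–H abstraction by a pre-oxidised allyl donor. 1,3-Diacetoxyacetone is olefinated with lithiated bis(pinacolato)borylmethane (LiTMP, THF, −78 °C, boron-Wittig) to give 2-[(4,4,5,5-tetramethyl-1,3,2-dioxaborolan-2-yl)methylidene]propane-1,3-diyl diacetate F1. Copper-catalysed oxidative O-alkenylation of 3 with this boronate (Cu(OAc)2 20 mol%, pyridine, air, CH2Cl2, rt) gives the enol ether 2-[(4-acetyl-2-formyl-5-hydroxyphenoxy)methylidene]propane-1,3-diyl diacetate F2. This compound is a γ-aryloxyallyl acetate. A zerovalent palladium catalyst with a chiral diphosphine ionises one acetate. With formic acid/Et3N as terminal reductant, the η1-allylpalladium species adds as a nucleophile to the formyl group through the same closed, cis-selective transition state. The product is 8, with the second acetate left in place.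

**Step 3.** The risks are reaction at the wrong hydroxyl group, double substitution and re-ionisation of the product. The fallback sets out from 3 and comes back at 5. 2-Methylidenepropane-1,3-diol is mono-acetylated (Ac2O, 1 equiv) to 2-(hydroxymethyl)prop-2-en-1-yl acetate F3. This alcohol is joined to 3 by Mitsunobu etherification (PPh3, diisopropyl azodicarboxylate, THF, 0 °C). The betaine deprotonates only the more acidic hydroxyl ortho to the formyl group. The step is irreversible, and the acetate is never activated, so no second substitution can occur.

**Step 5.** The risks are competing acylation of the phenol and partial isomerisation to the tiglate on long reaction times. The fallback sets out from 8 and comes back at 11. Both hydroxyl groups are acylated on purpose with excess 10 (2,6-lutidine, CH2Cl2, 40 °C). This gives (2R,3R)-5-acetyl-2-[3-(acetyloxy)prop-1-en-2-yl]-2,3-dihydro-1-benzofuran-3,6-diyl bis[(2Z)-2-methylbut-2-enoate] F4. Pyrrolidine (1.1 equiv, THF, 0 °C) then cleaves only the aryl ester, which the ortho acetyl group activates. The alkyl acetate and the benzylic angelate stay in place.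

## Further compounds
F1 | step 4 | 2-[(4,4,5,5-tetramethyl-1,3,2-dioxaborolan-2-yl)methylidene]propane-1,3-diyl diacetate | CC(=O)OCC(COC(C)=O)=CB1OC(C)(C)C(C)(C)O1
F2 | step 4 | 2-[(4-acetyl-2-formyl-5-hydroxyphenoxy)methylidene]propane-1,3-diyl diacetate | CC(=O)OCC(COC(C)=O)=COc1cc(O)c(C(C)=O)cc1C=O
F3 | step 3 | 2-(hydroxymethyl)prop-2-en-1-yl acetate | C=C(CO)COC(C)=O
F4 | step 5 | (2R,3R)-5-acetyl-2-[3-(acetyloxy)prop-1-en-2-yl]-2,3-dihydro-1-benzofuran-3,6-diyl bis[(2Z)-2-methylbut-2-enoate] | C=C(COC(C)=O)[C@H]1Oc2cc(OC(=O)/C(C)=C\C)c(C(C)=O)cc2[C@H]1OC(=O)/C(C)=C\C
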